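**Retrosynthetic overview** (ring atoms: C1 = carbinol carbon carrying CH2OBz, C2 = CHOBz, C3 = CHOH, C4=C5, C6 = CHCl)
- Enabling feature: the cyclohexene ring has its only carbon branch and a tertiary oxygen on C1, next to O-bearing C2, and the C4=C5 double bond lies between C3–O and C6–Cl on one face. The ring is therefore the cis-1,4-oxychlorination product of a cyclohexa-3,5-diene, in which C1/C6 are an α-oxyacrylic acid unit (CH2OBz = reduced carboxyl) and C2–C5 a 1-benzoyloxybutadiene.
- Endgame: primary benzoate ⇐ selective acylation; CH2OH and C3–OH ⇐ reduction of a C1→C3 bridging lactone; lactone plus C6–Cl ⇐ palladium-catalysed 1,4-chlorolactonisation of a diene hydroxy acid.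
- Key disconnection: C1–C2 (at the fully substituted carbon) and C5–C6 by Diels–Alder union of a dienyl benzoate with a chiral β-bromo-α-oxyacrylate, then loss of HBr to the diene.
- Ring order: dioxolanone auxiliary ring (step 1), cyclohexene ring (step 5), temporary γ-lactone ring (step 7, opened in step 8).
- Absolute configuration comes from (R)-lactic acid through the tert-butyl acetal carbon.

Key step: step 5

Assumption: the bromomethylidene dienophile is drawn and used as its Z isomer (bromine syn to the ring oxygen); the E isomer would only change the transient CHBr centre, which is made trigonal again in the same step.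

Step 1
Reactants: 1 (R)-lactic acid
Product: 2 (2R,5R)-2-tert-butyl-5-methyl-1,3-dioxolan-4-one (cis)
Conditions: pivalaldehyde, p-TsOH·H2O (cat.), H2SO4 (cat.), pentane, reflux with azeotropic removal of water; crystallisation from pentane/Et2O at −78 °C
Reagents that add atoms: pivalaldehyde, CC(C)(C)C=O
Why: Acid-catalysed acetalisation of the α-hydroxy acid gives the dioxolanone, and the new acetal centre is set cis to the C5 methyl group under thermodynamic control, the cis isomer being purified by crystallisation.

Step 2
Reactants: 2 (2R,5R)-2-tert-butyl-5-methyl-1,3-dioxolan-4-one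
Product: 4 (2R)-2-tert-butyl-5-methylidene-1,3-dioxolan-4-one, via tertiary bromide 3 (not isolated)
Conditions: NBS, AIBN (cat.), PhCF3, 85 °C; then Et3N, 0 °C → rt
Reagents that add atoms: none
Why: Radical bromination with NBS (Wohl–Ziegler type) should occur at the captodative C5–H, and E2 dehydrobromination then gives the exocyclic enol ether, the lactate centre being sacrificed while the acetal carbon keeps the chirality.

Step 3
Reactants: 4 (2R)-2-tert-butyl-5-methylidene-1,3-dioxolan-4-one
Product: 6 (2R,5Z)-5-(bromomethylidene)-2-tert-butyl-1,3-dioxolan-4-one, via dibromide 5 (not isolated)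
Conditions: Br2, CH2Cl2, −78 °C; then i-Pr2NEt, −78 → 0 °C
Reagents that add atoms: bromine, BrBr
Why: Bromination–dehydrobromination of an enol ether (electrophilic addition of bromine, then base-induced loss of HBr from the labile tertiary α-bromo acetal) should give the β-bromo enol ether, expected mainly as the Z isomer, with no new stereocentre.

Step 4
Reactants: 7 (E)-but-2-enal (crotonaldehyde)
Product: 8 (1E)-buta-1,3-dien-1-yl benzoate
Conditions: KOtBu, THF, −78 °C; then BzCl, −78 → 0 °C
Reagents that add atoms: benzoyl chloride, O=C(Cl)c1ccccc1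
Why: γ-Deprotonation gives the potassium dienolate, whose O-acylation (dienol ester formation) should give mainly the E dienyl benzoate, and any Z isomer is inert in step 5 and removed there.

Step 5
Reactants: 6 (2R,5Z)-5-(bromomethylidene)-2-tert-butyl-1,3-dioxolan-4-one; 8 (1E)-buta-1,3-dien-1-yl benzoate
Product: 10 (2R,5S,10R)-2-tert-butyl-4-oxo-1,3-dioxaspiro[4.5]deca-6,8-dien-10-yl benzoate, via bromo cycloadduct 9 (not isolated)
Conditions: 8 (3 equiv), BHT (cat.), PhMe, 110 °C, sealed tube; then DBU, 0 °C → rt; product kept cold and used promptly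
Reagents that add atoms: none
Why: A thermal, concerted but asynchronous normal-electron-demand Diels–Alder cycloaddition joins C5 of diene 8 to the β-carbon (C6) and C2 to the α-carbon (C1) of the captodative acrylate 6, and DBU then removes HBr from 9 by anti E2 elimination, which can only run towards C5 because C1 carries no hydrogen. The closest known reaction type is the exo- and face-selective cycloaddition of 2-tert-butyl-5-methylidene-1,3-dioxolan-4-ones with acyclic dienes, followed by an ordinary dehydrohalogenation. The cyclohexene ring is closed by intermolecular suprafacial [4+2] union of the two π systems, the dioxolanone becoming a spiro ring at C1. C1 is controlled by the tert-butyl group of the acetal, which blocks one face of the planar dienophile so that the diene adds anti to it; C2 is controlled relative to C1 by the E geometry of the dienyl ester together with the exo transition state (lactone carbonyl away from the diene, ring oxygen under it), which places the C1–O bond and the C2 benzoate cis; the CHBr centre of 9 is only transient. The step needs ortho regiochemistry, secured by the 1-benzoyloxy donor (largest HOMO coefficient at the unsubstituted diene terminus) matched with the carbonyl on C1 (largest LUMO coefficient at C6), and exo and facial selectivity, secured by the s-cis-locked α-alkylidene lactone and the acetal. Delaying the elimination until the dienophile is consumed should keep the product diene out of a second cycloaddition.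

Step 6
Reactants: 10 (2R,5S,10R)-2-tert-butyl-4-oxo-1,3-dioxaspiro[4.5]deca-6,8-dien-10-yl benzoate
Product: 11 (1S,2R)-2-(benzoyloxy)-1-hydroxycyclohexa-3,5-diene-1-carboxylic acid
Conditions: LiOH·H2O (1.1 equiv), THF–H2O (3:1), 0 °C; then 1 M HCl to pH 3–4 at 0 °C; used at once
Reagents that add atoms: lithium hydroxide, [Li+].[OH-]
Why: Chemoselective ester hydrolysis is expected because the activated acylal-type lactone carbonyl should react with one equivalent of hydroxide much faster than the hindered secondary benzoate, releasing pivalaldehyde, the C1 hydroxyl and the carboxylic acid without touching a stereocentre.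

Step 7
Reactants: 11 (1S,2R)-2-(benzoyloxy)-1-hydroxycyclohexa-3,5-diene-1-carboxylic acid
Product: 12 (1S,2R,5S,8R)-2-chloro-1-hydroxy-7-oxo-6-oxabicyclo[3.2.1]oct-3-en-8-yl benzoate
Conditions: Pd(OAc)2 (5 mol %), LiCl (2.5 equiv), p-benzoquinone (2 equiv), acetone–AcOH (4:1), 20 °C
Reagents that add atoms: lithium chloride, [Li+].[Cl-]
Why: In this palladium-catalysed oxidative 1,4-chlorolactonisation of a conjugated diene, divalent palladium bound to the upper face of C3=C4 should be attacked from below by the C1 carboxylate (anti oxypalladation, closing the five-membered lactone and setting C3), and the resulting π-allyl complex over C4–C6 should be opened by external chloride anti to palladium at C6, the terminus remote from the new C3–O bond, so that C3–O and C6–Cl end up cis to each other and trans to the C1 hydroxyl and C2 benzoate, while benzoquinone returns zerovalent palladium to the divalent state.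

Step 8
Reactants: 12 (1S,2R,5S,8R)-2-chloro-1-hydroxy-7-oxo-6-oxabicyclo[3.2.1]oct-3-en-8-yl benzoate
Product: 13 (1R,2R,3R,6S)-3-chloro-2,6-dihydroxy-2-(hydroxymethyl)cyclohex-4-en-1-yl benzoate
Conditions: NaBH4, THF–EtOH, −20 → 0 °C; pH 7 phosphate buffer quench
Reagents that add atoms: none
Why: Hydride reduction of the strained α-hydroxy γ-lactone, whose carbonyl is activated by the α-oxygen, should be much faster than reduction of the aryl ester or attack on the allylic chloride, and it releases the C3 hydroxyl and the hydroxymethyl group without touching a stereocentre.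

Step 9
Reactants: 13 (1R,2R,3R,6S)-3-chloro-2,6-dihydroxy-2-(hydroxymethyl)cyclohex-4-en-1-yl benzoate
Product: 14 [(1R,2R,5S,6R)-6-(benzoyloxy)-2-chloro-1,5-dihydroxycyclohex-3-en-1-yl]methyl benzoate (target)
Conditions: BzCl (1.05 equiv), 2,4,6-collidine, CH2Cl2, −40 → 0 °C
Reagents that add atoms: benzoyl chloride, O=C(Cl)c1ccccc1
Why: Selective esterification of the primary hydroxyl with one equivalent of benzoyl chloride and a hindered pyridine base at low temperature should leave the secondary allylic C3 hydroxyl and the tertiary C1 hydroxyl free and give the target.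

**Compound list**
1 | (R)-lactic acid | C[C@@H](O)C(=O)O | starting material
2 | (2R,5R)-2-tert-butyl-5-methyl-1,3-dioxolan-4-one (tert-butyl and methyl cis) | C[C@H]1O[C@@H](C(C)(C)C)OC1=O | intermediate
3 | (2S,5S)-5-bromo-2-tert-butyl-5-methyl-1,3-dioxolan-4-one (bromine trans to tert-butyl) | C[C@@]1(Br)O[C@@H](C(C)(C)C)OC1=O | intermediate
4 | (2R)-2-tert-butyl-5-methylidene-1,3-dioxolan-4-one | C=C1O[C@@H](C(C)(C)C)OC1=O | intermediate
5 | (2S)-5-bromo-5-(bromomethyl)-2-tert-butyl-1,3-dioxolan-4-one (mixture at C5) | BrCC1(Br)O[C@@H](C(C)(C)C)OC1=O | intermediate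
6 | (2R,5Z)-5-(bromomethylidene)-2-tert-butyl-1,3-dioxolan-4-one | Br/C=C1\O[C@@H](C(C)(C)C)OC1=O | intermediate
7 | (E)-but-2-enal (crotonaldehyde) | C/C=C/C=O | starting material
8 | (1E)-buta-1,3-dien-1-yl benzoate | C=C/C=C/OC(=O)c1ccccc1 | intermediate
9 | (2R,5S,6R,10S)-10-bromo-2-tert-butyl-4-oxo-1,3-dioxaspiro[4.5]dec-7-en-6-yl benzoate (ring oxygen, benzoate and bromine on one face) | O=C1O[C@H](C(C)(C)C)O[C@]12[C@@H](Br)CC=C[C@H]2OC(=O)c1ccccc1 | intermediate
10 | (2R,5S,10R)-2-tert-butyl-4-oxo-1,3-dioxaspiro[4.5]deca-6,8-dien-10-yl benzoate | O=C1O[C@H](C(C)(C)C)O[C@]12C=CC=C[C@H]2OC(=O)c1ccccc1 | intermediate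
11 | (1S,2R)-2-(benzoyloxy)-1-hydroxycyclohexa-3,5-diene-1-carboxylic acid (OH and OBz cis) | OC(=O)[C@]1(O)C=CC=C[C@H]1OC(=O)c1ccccc1 | intermediate
12 | (1S,2R,5S,8R)-2-chloro-1-hydroxy-7-oxo-6-oxabicyclo[3.2.1]oct-3-en-8-yl benzoate | O=C1O[C@H]2C=C[C@@H](Cl)[C@]1(O)[C@@H]2OC(=O)c1ccccc1 | intermediate
13 | (1R,2R,3R,6S)-3-chloro-2,6-dihydroxy-2-(hydroxymethyl)cyclohex-4-en-1-yl benzoate | OC[C@]1(O)[C@H](Cl)C=C[C@H](O)[C@H]1OC(=O)c1ccccc1 | intermediate
14 | [(1R,2R,5S,6R)-6-(benzoyloxy)-2-chloro-1,5-dihydroxycyclohex-3-en-1-yl]methyl benzoate | O=C(OC[C@]1(O)[C@H](Cl)C=C[C@H](O)[C@H]1OC(=O)c1ccccc1)c1ccccc1 | target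

**Totals**
Total steps: 9. Longest linear sequence: 8 steps (1, 2, 3, 5, 6, 7, 8, 9).

**Steps most likely to fail**

Step 7. Risk: chloride may attack the wrong terminus of the allyl unit (C4 instead of C6), or acetate may capture the intermediate, and the dihydroarene-type diene may aromatise in the acidic medium. Fallback from 9 to 12: cycloadduct 9 is isolated without the DBU treatment, so that the halogen on C6 is carried through instead of being reinstalled. LiOH as in step 6 should give the bromo hydroxy acid F5. Iodolactonisation (I2, NaHCO3, MeCN–H2O, 0 °C) should give the bromo iodolactone F6, with the carboxylate adding to C3 from below and iodine on C4 above. DBU (PhMe, rt) should remove HI through the anti hydrogen on C5 to give the allylic bromide lactone F7. LiCl in DMF (Finkelstein-type exchange, SN2 with inversion at C6) should then give 12.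

Step 5. Risk: the β-bromo substituent may slow the cycloaddition so that thermal loss of HBr, polymerisation of the dienyl ester or erosion of exo selectivity compete. Fallback from 4 and 8 to 11: the unbrominated dienophile 4 and diene 8 are heated (PhMe, 100 °C) to give the spiro cyclohexene adduct F1 by the same C1–C2/C5–C6 cycloaddition. LiOH as in step 6 should give the cyclohexene hydroxy acid F2. Iodolactonisation (I2, NaHCO3, MeCN–H2O) should give the iodolactone F3, and DBU the ene-lactone F4. Pd(PPh3)4 (cat.) with Et3N in THF at 50 °C should then open the allylic lactone (ionisation by zerovalent palladium, syn β-hydride elimination from C6) to give diene acid 11 after acidification.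

Step 8. Risk: under the basic borohydride conditions the benzoyl group may migrate from the C2 oxygen to a newly freed hydroxyl, giving regioisomeric esters. Fallback from 12 to 14: LiBH4 (excess, THF, 0 °C) reduces lactone and benzoate together to give the chloro tetraol F8. BzCl and collidine as in step 9 should give the primary benzoate F9. PhC(OMe)3 with CSA (cat.) in CH2Cl2 should form the cyclic orthobenzoate F10 on the cis C1/C2 diol. AcOH–H2O (4:1) at rt should open it with the acyl group on the secondary C2 oxygen, giving 14.

**Further compounds**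
F1 | step 5 | (2R,5S,6R)-2-tert-butyl-4-oxo-1,3-dioxaspiro[4.5]dec-7-en-6-yl benzoate | O=C1O[C@H](C(C)(C)C)O[C@]12CCC=C[C@H]2OC(=O)c1ccccc1
F2 | step 5 | (1S,2R)-2-(benzoyloxy)-1-hydroxycyclohex-3-ene-1-carboxylic acid | OC(=O)[C@]1(O)CCC=C[C@H]1OC(=O)c1ccccc1
F3 | step 5 | (1S,4R,5R,8R)-1-hydroxy-4-iodo-7-oxo-6-oxabicyclo[3.2.1]octan-8-yl benzoate | O=C1O[C@H]2[C@H](I)CC[C@]1(O)[C@@H]2OC(=O)c1ccccc1
F4 | step 5 | (1S,5S,8R)-1-hydroxy-7-oxo-6-oxabicyclo[3.2.1]oct-3-en-8-yl benzoate | O=C1O[C@H]2C=CC[C@]1(O)[C@@H]2OC(=O)c1ccccc1
F5 | step 7 | (1S,2R,6S)-2-(benzoyloxy)-6-bromo-1-hydroxycyclohex-3-ene-1-carboxylic acid | OC(=O)[C@]1(O)[C@@H](Br)CC=C[C@H]1OC(=O)c1ccccc1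
F6 | step 7 | (1S,2S,4R,5R,8R)-2-bromo-1-hydroxy-4-iodo-7-oxo-6-oxabicyclo[3.2.1]octan-8-yl benzoate | O=C1O[C@H]2[C@H](I)C[C@H](Br)[C@]1(O)[C@@H]2OC(=O)c1ccccc1
F7 | step 7 | (1S,2S,5S,8R)-2-bromo-1-hydroxy-7-oxo-6-oxabicyclo[3.2.1]oct-3-en-8-yl benzoate | O=C1O[C@H]2C=C[C@H](Br)[C@]1(O)[C@@H]2OC(=O)c1ccccc1
F8 | step 8 | (1R,2R,3S,6R)-6-chloro-1-(hydroxymethyl)cyclohex-4-ene-1,2,3-triol | OC[C@]1(O)[C@H](Cl)C=C[C@H](O)[C@H]1O
F9 | step 8 | [(1R,2R,5S,6R)-2-chloro-1,5,6-trihydroxycyclohex-3-en-1-yl]methyl benzoate | O=C(OC[C@]1(O)[C@H](Cl)C=C[C@H](O)[C@H]1O)c1ccccc1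
F10 | step 8 | cyclic methyl orthobenzoate of F9 across the C1 and C2 oxygens (mixture at the orthoester carbon) | O=C(OC[C@@]12OC(OC)(c3ccccc3)O[C@@H]1[C@@H](O)C=C[C@H]2Cl)c1ccccc1
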